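**Retrosynthetic overview**
- Feature: ring B (C5–C10, drimane numbering) is (R)-carvone atom for atom. The ketone is C9, the methyl-bearing alkene is C7=C8 with C12, the stereocentre is C5, and the isopropenyl carbon is the gem-dimethyl carbon C4 of ring A.
- Late stage: the C6 ester comes from a Yamaguchi coupling with the trienoic acid made from sorbaldehyde. The 6β-OH comes from α-face reduction of a 7-en-6-one, and the C12 aldehyde from SeO2 oxidation of the carvone methyl group.
- Ring-B oxygens: C9–OH and C6=O are installed together by singlet-oxygen [4+2] addition across a 6,8-dienoate followed by Kornblum–DeLaMare opening. C11 comes from carbonylation of the C9 dienyl triflate, and the C1 carbonyl is removed through its enol triflate.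
- Ring order: ring B is bought. Ring A is closed at C3–C4 by iron-hydride HAT radical 6-endo addition of the isopropenyl group to an acryloyl group on C10. C10 is set beforehand by methylation and then an acrolein aldol anti to the isopropenyl group.

Key step: step 4

Assumption: the target is treated as the open 12-aldehyde/11-acid form as drawn, and 3 and 6 are carried as epimer mixtures at centres that the following step erases.

**Step 1**
Reactants: 1 (R)-(−)-carvone
Product: 3 (5R,6S)-2,6-dimethyl-5-(prop-1-en-2-yl)cyclohex-2-en-1-one (trans-6-methylcarvone, major epimer drawn), via lithium α′-enolate of carvone 2 (not isolated)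
Conditions: LDA, THF, −78 °C; MeI, −78 → 0 °C
Reagents that add atoms: iodomethane, CI
Why: Kinetic α′-deprotonation gives the cross-conjugated enolate 2, and its enolate alkylation (SN2 on MeI) should occur mainly anti to the isopropenyl group, the new centre being planarised again in step 2 so that its epimer composition does not matter.

**Step 2**
Reactants: 3 trans-6-methylcarvone; 4 acrolein
Product: 6 (5S,6R)-6-(1-hydroxyprop-2-en-1-yl)-2,6-dimethyl-5-(prop-1-en-2-yl)cyclohex-2-en-1-one (carbinol epimers), via lithium enolate of 6-methylcarvone 5 (not isolated)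
Conditions: LDA, THF, −78 → 0 → −78 °C; acrolein, −78 °C; AcOH quench at −78 °C
Reagents that add atoms: none
Why: Aldol addition, in which the fully substituted enolate 5 adds 1,2 to acrolein from the face anti to the C5 isopropenyl group and so fixes quaternary C10 (methyl β, C1 chain trans to isopropenyl), while the cold acidic quench forestalls retro-aldol and the carbinol centre is erased in step 3.

**Step 3**
Reactants: 6 aldol adduct
Product: 7 (5S,6R)-6-acryloyl-2,6-dimethyl-5-(prop-1-en-2-yl)cyclohex-2-en-1-one (acryloyl trans to isopropenyl)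
Conditions: Dess–Martin periodinane, CH2Cl2, 0 °C → rt
Reagents that add atoms: none
Why: Dess–Martin oxidation turns the secondary allylic alcohol into the vinyl ketone under non-basic conditions, so neither retro-aldol cleavage at quaternary C10 nor Michael addition to the new enone should intervene.

**Step 4**
Reactants: 7 6-acryloyl-6-methylcarvone
Product: 8 (4aS,8aR)-2,5,5,8a-tetramethyl-4,4a,5,6,7,8a-hexahydronaphthalene-1,8-dione (trans-fused 11-nordrim-7-ene-1,9-dione)
Conditions: Fe(acac)3 (30 mol %), PhSiH3, EtOH/ethylene glycol 5:1, 0.02 M, 60 °C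
Reagents that add atoms: none
Why: An iron hydride formed from Fe(acac)3 and PhSiH3 transfers a hydrogen atom to the CH2 terminus of the isopropenyl group (Markovnikov), which makes it the second methyl on C4 and leaves the nucleophilic tertiary C4 radical; this radical adds to the terminal carbon C3 of the acryloyl group, and the resulting C2 α-keto radical is reduced to the iron enolate and protonated by ethanol. The closest known reaction type is the iron-catalysed HAT reductive olefin coupling (Giese-type radical conjugate addition) in its intramolecular form. Ring A (C4–C5–C10–C1–C2–C3) closes in the 6-endo-trig mode, preferred over 5-exo attack at C2 because it is polarity-matched and gives a carbonyl-stabilised rather than a primary radical. No new stereocentre arises, since C4 becomes CMe2 and C2 becomes CH2, and the trans ring fusion follows from C5 and C10 of 7, whose two reacting arms are trans-diequatorial. The step needs HAT to the electron-rich 1,1-disubstituted alkene in the presence of two enones; this is secured by the faster HAT to that alkene, by the trisubstituted C7=C8 enone being out of reach of the C4 radical (only a four-membered or bridged ring could form), and by high dilution, which suppresses intermolecular addition to the vinyl ketone.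

**Step 5**
Reactants: 8 trans-decalin-1,9-dione
Product: 10 9-oxo-11-nordrima-1,7-dien-1-yl trifluoromethanesulfonate, via potassium C1 enolate of the dione 9 (not isolated)
Conditions: KHMDS, THF, −78 °C; PhNTf2, −78 → 0 °C
Reagents that add atoms: N-phenylbis(trifluoromethanesulfonimide), O=S(=O)(N(c1ccccc1)S(=O)(=O)C(F)(F)F)C(F)(F)F
Why: Kinetic deprotonation takes the C2 α-protons of the saturated ketone (C10 is quaternary and the γ-protons of the enone are removed far more slowly), and O-sulfonylation of enolate 9 gives the enol triflate.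

**Step 6**
Reactants: 10 C1 enol triflate
Product: 11 11-nordrima-1,7-dien-9-one
Conditions: Pd(OAc)2 (5 mol %), PPh3, HCO2H, Et3N, DMF, 60 °C
Reagents that add atoms: none
Why: Palladium-catalysed formate reduction of an enol triflate (oxidative addition, formate exchange, decarboxylation, reductive elimination) replaces C1–OTf by C1–H and leaves the enone alone.

**Step 7**
Reactants: 11 11-nordrima-1,7-dien-9-one
Product: 12 (4aS,8aS)-2,5,5,8a-tetramethyl-4a,5,6,7,8,8a-hexahydronaphthalen-1(4H)-one (11-nordrim-7-en-9-one)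
Conditions: H2 (1 atm), RhCl(PPh3)3 (10 mol %), toluene/EtOH, rt
Reagents that add atoms: none
Why: Homogeneous hydrogenation with Wilkinson's catalyst saturates the cis-disubstituted C1=C2 alkene and spares the trisubstituted conjugated C7=C8 alkene, the same selectivity that turns steroidal 1,4-dien-3-ones into 4-en-3-ones.

**Step 8**
Reactants: 12 11-nordrim-7-en-9-one
Product: 14 11-nordrima-6,8-dien-9-yl trifluoromethanesulfonate, via potassium 6,8-dienolate 13 (not isolated)
Conditions: KHMDS, THF, −78 → −20 °C; PhNTf2, −78 → 0 °C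
Reagents that add atoms: N-phenylbis(trifluoromethanesulfonimide), O=S(=O)(N(c1ccccc1)S(=O)(=O)C(F)(F)F)C(F)(F)F
Why: With no α′-proton available the base removes a γ-proton at C6, and O-triflation of the extended dienolate 13 gives the homoannular dienyl triflate (dienol triflate formation as practised on steroidal 4-en-3-ones).

**Step 9**
Reactants: 14 dienyl triflate
Product: 15 2-(trimethylsilyl)ethyl drima-6,8-dien-11-oate
Conditions: Pd(OAc)2 (10 mol %), dppf, CO (1 atm), Me3SiCH2CH2OH, Et3N, DMF, 70 °C
Reagents that add atoms: carbon monoxide, [C-]#[O+]; 2-(trimethylsilyl)ethanol, C[Si](C)(C)CCO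
Why: Palladium-catalysed alkoxycarbonylation of an enol triflate installs C11 directly as a fluoride-labile ester, the hindrance being comparable to that of 2,6,6-trimethylcyclohexenyl triflate, which undergoes this reaction.

**Step 10**
Reactants: 15 dienoate
Product: 17 2-(trimethylsilyl)ethyl 9α-hydroxy-6-oxodrim-7-en-11-oate, via 2-(trimethylsilyl)ethyl 6α,9α-epidioxydrim-7-en-11-oate 16 (not isolated)
Conditions: O2, tetraphenylporphyrin (1 mol %), white LED, CH2Cl2, −20 °C; then Et3N, 0 °C → rt
Reagents that add atoms: dioxygen, O=O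
Why: Singlet oxygen adds [4+2] across C6 and C9 of the cisoid ring-B diene from the α face, opposite the axial C10 and C4β methyl groups, which sets C9 (O α, ester β), and the amine then removes the only proton α to the peroxide (H6) in a Kornblum–DeLaMare rearrangement that gives the γ-hydroxy enone regiospecifically.

**Step 11**
Reactants: 17 9α-hydroxy-7-en-6-one
Product: 18 2-(trimethylsilyl)ethyl 9α-hydroxy-6,12-dioxodrim-7-en-11-oate
Conditions: SeO2 (2.5 equiv), 1,4-dioxane, 90 °C
Reagents that add atoms: selenium dioxide, O=[Se]=O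
Why: Riley-type SeO2 oxidation (ene reaction, [2,3]-shift, further oxidation) takes the γ-methyl group C12 to the aldehyde, C12 carrying the only allylic hydrogens because C9 is fully substituted, as in the known oxidation of the ring methyl of 4-hydroxy-3-methylcyclohex-2-enones.

**Step 12**
Reactants: 18 keto aldehyde
Product: 19 2-(trimethylsilyl)ethyl 9α-hydroxy-12,12-dimethoxy-6-oxodrim-7-en-11-oate
Conditions: HC(OMe)3, MeOH, PPTS (10 mol %), rt
Reagents that add atoms: trimethyl orthoformate, COC(OC)OC
Why: Acid-catalysed acetalisation with orthoformate is chemoselective for the aldehyde over the hindered conjugated C6 ketone and masks C12 for the hydride step.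

**Step 13**
Reactants: 19 keto acetal
Product: 20 2-(trimethylsilyl)ethyl 6β,9α-dihydroxy-12,12-dimethoxydrim-7-en-11-oate
Conditions: NaBH4, CeCl3·7H2O, MeOH, −78 → −20 °C
Reagents that add atoms: none
Why: Luche 1,2-reduction, in which hydride reaches C6 from the α face because the β face is blocked by the syn-axial C10 and C4β methyl groups, so the axial 6β-alcohol should form while ester and acetal stay inert.

**Step 14**
Reactants: 21 sorbaldehyde, (2E,4E)-hexa-2,4-dienal
Product: 22 (2E,4E,6E)-octa-2,4,6-trienoic acid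
Conditions: malonic acid, pyridine, piperidine (cat.), 90 °C
Reagents that add atoms: malonic acid, OC(=O)CC(=O)O
Why: Doebner–Knoevenagel condensation with decarboxylation adds an E-configured acrylic acid unit and keeps the two existing E alkenes.

**Step 15**
Reactants: 20 6β-alcohol; 22 trienoic acid
Product: 24 2-(trimethylsilyl)ethyl 9α-hydroxy-12,12-dimethoxy-6β-[(2E,4E,6E)-octa-2,4,6-trienoyloxy]drim-7-en-11-oate, via (2E,4E,6E)-octa-2,4,6-trienoic 2,4,6-trichlorobenzoic anhydride 23 (not isolated)
Conditions: 22, 2,4,6-trichlorobenzoyl chloride, Et3N, toluene, rt; then 20, DMAP, toluene, 50 °C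
Reagents that add atoms: 2,4,6-trichlorobenzoyl chloride, O=C(Cl)c1c(Cl)cc(Cl)cc1Cl (its atoms stay only in 23)
Why: Yamaguchi esterification, in which DMAP attacks mixed anhydride 23 at the less hindered trienoyl carbonyl and the acylpyridinium acylates the secondary 6β-OH with retention at C6, the tertiary 9α-OH being too hindered to react.

**Step 16**
Reactants: 24 trienoate acetal
Product: 25 2-(trimethylsilyl)ethyl 9α-hydroxy-12-oxo-6β-[(2E,4E,6E)-octa-2,4,6-trienoyloxy]drim-7-en-11-oate
Conditions: PPTS (20 mol %), acetone/H2O 10:1, rt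
Reagents that add atoms: water, O
Why: Mild acid-catalysed hydrolysis of the allylic dimethyl acetal frees the enal under conditions that leave both esters, the triene and the tertiary alcohol untouched.

**Step 17**
Reactants: 25 enal silylethyl ester
Product: 26 ustusoic acid B
Conditions: TBAF/AcOH (1:1), THF, 0 °C → rt
Reagents that add atoms: none
Why: Fluoride attacks silicon, remote from the hindered C11 carbonyl, and β-elimination frees the acid, while the acetic acid buffer protects the trienoate and the enal from base.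

**Compound list**

| No. | Name | SMILES | Role |
|---|---|---|---|
| 1 | (R)-(−)-carvone | CC1=CC[C@H](CC1=O)C(C)=C | starting material |
| 2 | lithium α′-enolate of carvone | C1C=C(C)C(O[Li])=C[C@@H]1C(C)=C | intermediate |
| 3 | (5R,6S)-2,6-dimethyl-5-(prop-1-en-2-yl)cyclohex-2-en-1-one | C1C=C(C)C(=O)[C@@H](C)[C@@H]1C(C)=C | intermediate |
| 4 | acrolein | C=CC=O | starting material |
| 5 | lithium enolate of 6-methylcarvone | C1C=C(C)C(O[Li])=C(C)[C@@H]1C(C)=C | intermediate |
| 6 | (5S,6R)-6-(1-hydroxyprop-2-en-1-yl)-2,6-dimethyl-5-(prop-1-en-2-yl)cyclohex-2-en-1-one (carbinol epimers) | C1C=C(C)C(=O)[C@@](C)(C(O)C=C)[C@@H]1C(C)=C | intermediate |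
| 7 | (5S,6R)-6-acryloyl-2,6-dimethyl-5-(prop-1-en-2-yl)cyclohex-2-en-1-one | C1C=C(C)C(=O)[C@@](C)(C(=O)C=C)[C@@H]1C(C)=C | intermediate |
| 8 | (4aS,8aR)-2,5,5,8a-tetramethyl-4,4a,5,6,7,8a-hexahydronaphthalene-1,8-dione | C1C=C(C)C(=O)[C@@]2(C)C(=O)CCC(C)(C)[C@H]12 | intermediate |
| 9 | potassium C1 enolate of 8 | C1C=C(C)C(=O)[C@@]2(C)C(O[K])=CCC(C)(C)[C@H]12 | intermediate |
| 10 | 9-oxo-11-nordrima-1,7-dien-1-yl triflate | C1C=C(C)C(=O)[C@@]2(C)C(OS(=O)(=O)C(F)(F)F)=CCC(C)(C)[C@H]12 | intermediate |
| 11 | 11-nordrima-1,7-dien-9-one | C1C=C(C)C(=O)[C@@]2(C)C=CCC(C)(C)[C@H]12 | intermediate |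
| 12 | (4aS,8aS)-2,5,5,8a-tetramethyl-4a,5,6,7,8,8a-hexahydronaphthalen-1(4H)-one | C1C=C(C)C(=O)[C@@]2(C)CCCC(C)(C)[C@H]12 | intermediate |
| 13 | potassium 6,8-dienolate of 12 | C1=CC(C)=C(O[K])[C@@]2(C)CCCC(C)(C)[C@H]12 | intermediate |
| 14 | 11-nordrima-6,8-dien-9-yl triflate | C1=CC(C)=C(OS(=O)(=O)C(F)(F)F)[C@@]2(C)CCCC(C)(C)[C@H]12 | intermediate |
| 15 | 2-(trimethylsilyl)ethyl drima-6,8-dien-11-oate | C1=CC(C)=C(C(=O)OCC[Si](C)(C)C)[C@@]2(C)CCCC(C)(C)[C@H]12 | intermediate |
| 16 | 2-(trimethylsilyl)ethyl 6α,9α-epidioxydrim-7-en-11-oate | [C@H]13C=C(C)[C@](OO3)(C(=O)OCC[Si](C)(C)C)[C@@]2(C)CCCC(C)(C)[C@H]12 | intermediate |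
| 17 | 2-(trimethylsilyl)ethyl 9α-hydroxy-6-oxodrim-7-en-11-oate | O=C1C=C(C)[C@](O)(C(=O)OCC[Si](C)(C)C)[C@@]2(C)CCCC(C)(C)[C@H]12 | intermediate |
| 18 | 2-(trimethylsilyl)ethyl 9α-hydroxy-6,12-dioxodrim-7-en-11-oate | O=C1C=C(C=O)[C@](O)(C(=O)OCC[Si](C)(C)C)[C@@]2(C)CCCC(C)(C)[C@H]12 | intermediate |
| 19 | 2-(trimethylsilyl)ethyl 9α-hydroxy-12,12-dimethoxy-6-oxodrim-7-en-11-oate | O=C1C=C(C(OC)OC)[C@](O)(C(=O)OCC[Si](C)(C)C)[C@@]2(C)CCCC(C)(C)[C@H]12 | intermediate |
| 20 | 2-(trimethylsilyl)ethyl 6β,9α-dihydroxy-12,12-dimethoxydrim-7-en-11-oate | O[C@@H]1C=C(C(OC)OC)[C@](O)(C(=O)OCC[Si](C)(C)C)[C@@]2(C)CCCC(C)(C)[C@H]12 | intermediate |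
| 21 | sorbaldehyde | C/C=C/C=C/C=O | starting material |
| 22 | (2E,4E,6E)-octa-2,4,6-trienoic acid | C/C=C/C=C/C=C/C(=O)O | intermediate |
| 23 | (2E,4E,6E)-octa-2,4,6-trienoic 2,4,6-trichlorobenzoic anhydride | C/C=C/C=C/C=C/C(=O)OC(=O)c1c(Cl)cc(Cl)cc1Cl | intermediate |
| 24 | 2-(trimethylsilyl)ethyl 9α-hydroxy-12,12-dimethoxy-6β-[(2E,4E,6E)-octa-2,4,6-trienoyloxy]drim-7-en-11-oate | C/C=C/C=C/C=C/C(=O)O[C@@H]1C=C(C(OC)OC)[C@](O)(C(=O)OCC[Si](C)(C)C)[C@@]2(C)CCCC(C)(C)[C@H]12 | intermediate |
| 25 | 2-(trimethylsilyl)ethyl 9α-hydroxy-12-oxo-6β-[(2E,4E,6E)-octa-2,4,6-trienoyloxy]drim-7-en-11-oate | C/C=C/C=C/C=C/C(=O)O[C@@H]1C=C(C=O)[C@](O)(C(=O)OCC[Si](C)(C)C)[C@@]2(C)CCCC(C)(C)[C@H]12 | intermediate |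
| 26 | ustusoic acid B | C/C=C/C=C/C=C/C(=O)O[C@@H]1C=C(C=O)[C@](O)(C(=O)O)[C@@]2(C)CCCC(C)(C)[C@H]12 | target |

**Step count**
- Total step count: 17.
- Longest linear sequence: 16 steps from (R)-carvone (steps 1–13 and 15–17). Step 14 is the one-step side branch.

**Steps most likely to fail**

Step 4.
- What may go wrong: the iron hydride may transfer hydrogen to the vinyl ketone instead of the isopropenyl group. The labile acceptor may oligomerise, or the C4 radical may be reduced before it closes the ring.
- Fallback: it sets out from 7 and returns at 8. It generates the same radical by halogen abstraction, so the two alkenes no longer compete for a metal hydride.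
- HBr in AcOH at 0 °C adds in the Markovnikov sense to the isopropenyl group and in the conjugate sense to the vinyl ketone. This gives (5R,6R)-6-(3-bromopropanoyl)-5-(2-bromopropan-2-yl)-2,6-dimethylcyclohex-2-en-1-one F1.
- Et3N in Et2O at 0 °C removes HBr only from the β-bromo ketone (E1cB) and gives (5R,6R)-6-acryloyl-5-(2-bromopropan-2-yl)-2,6-dimethylcyclohex-2-en-1-one F2.
- Slow addition of Bu3SnH with Et3B/air in toluene abstracts the tertiary bromine. The C4 radical then closes 6-endo onto the acryloyl group to give 8.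

Step 10.
- What may go wrong: the ester lowers the nucleophilicity of the diene. The boat that ring B must adopt in the 6,9-bridged peroxide also strains the trans ring fusion. The cycloaddition may therefore be slow, and an ene reaction at the C5–H/C6=C7 unit or photodegradation may overtake it.
- Fallback: it sets out from 15 and returns at 17. It places the two oxygens one after the other by polar chemistry.
- mCPBA (NaHCO3, CH2Cl2, 0 °C) epoxidises the electron-richer distal C6=C7 bond from the α face. This gives 2-(trimethylsilyl)ethyl 6α,7α-epoxydrim-8-en-11-oate F3.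
- LDA (THF, −78 °C) removes a proton from C12, the only γ-position that bears hydrogen and the one syn to the ester. The dienolate is hydroxylated at C9 from the α face with 2-(phenylsulfonyl)-3-phenyloxaziridine. This gives 2-(trimethylsilyl)ethyl 6α,7α-epoxy-9α-hydroxydrim-8(12)-en-11-oate F4.
- Pd(PPh3)4 isomerises the vinyl epoxide to 2-(trimethylsilyl)ethyl 9α-hydroxy-6-oxodrim-8(12)-en-11-oate F5, which DBU conjugates to 17.

Step 11.
- What may go wrong: the doubly deactivated alkene may react sluggishly. The oxidation may stall at the C12 alcohol stage, where cyclisation of that hydroxyl onto the C11 ester would drain material.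
- Fallback: it sets out from 17 and returns at 18, and it never passes through a free C12 alcohol.
- Wohl–Ziegler bromination (NBS, AIBN, PhCF3, 80 °C) of the γ-methyl group gives 2-(trimethylsilyl)ethyl 12-bromo-9α-hydroxy-6-oxodrim-7-en-11-oate F6.
- N-Methylmorpholine N-oxide (MeCN, 4 Å molecular sieves, rt) converts the allylic bromide into aldehyde 18 by displacement and elimination (Kornblum-type N-oxide oxidation).

**Further compounds**
F1 | step 4 | (5R,6R)-6-(3-bromopropanoyl)-5-(2-bromopropan-2-yl)-2,6-dimethylcyclohex-2-en-1-one | C1C=C(C)C(=O)[C@@](C)(C(=O)CCBr)[C@@H]1C(C)(C)Br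
F2 | step 4 | (5R,6R)-6-acryloyl-5-(2-bromopropan-2-yl)-2,6-dimethylcyclohex-2-en-1-one | C1C=C(C)C(=O)[C@@](C)(C(=O)C=C)[C@@H]1C(C)(C)Br
F3 | step 10 | 2-(trimethylsilyl)ethyl 6α,7α-epoxydrim-8-en-11-oate | [C@H]1(O3)[C@@H]3C(C)=C(C(=O)OCC[Si](C)(C)C)[C@@]2(C)CCCC(C)(C)[C@H]12
F4 | step 10 | 2-(trimethylsilyl)ethyl 6α,7α-epoxy-9α-hydroxydrim-8(12)-en-11-oate | [C@H]1(O3)[C@@H]3C(=C)[C@](O)(C(=O)OCC[Si](C)(C)C)[C@@]2(C)CCCC(C)(C)[C@H]12
F5 | step 10 | 2-(trimethylsilyl)ethyl 9α-hydroxy-6-oxodrim-8(12)-en-11-oate | O=C1CC(=C)[C@](O)(C(=O)OCC[Si](C)(C)C)[C@@]2(C)CCCC(C)(C)[C@H]12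
F6 | step 11 | 2-(trimethylsilyl)ethyl 12-bromo-9α-hydroxy-6-oxodrim-7-en-11-oate | O=C1C=C(CBr)[C@](O)(C(=O)OCC[Si](C)(C)C)[C@@]2(C)CCCC(C)(C)[C@H]12
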